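1. What is charged stays in the closed flask, so whatever is missing once substrate and target are counted must sit somewhere else. I called this missing part R. The readings give R without anyone measuring it, whichever species it holds.

| flask | substrate | remark | time |
|---|---|---|---|
| green | 0.067 M | run made earlier |  |
| violet | 0.15 M | run made earlier |  |
| elm | 0.10 M |  | 4.0 min |
| cedar | 0.10 M |  | 6.0 min |
| oak | 0.10 M |  | 10 min |

- green (time / min: target / %, substrate / %): 0.417: 12.3, 85.7; 0.833: 22.1, 75.9; 2.00: 30.3, 58.2; 5.00: 27.0, 40.2
- violet (time / min: target / %, substrate / %): 0.667: 32.3, 62.6; 1.50: 43.2, 46.0; 3.00: 41.2, 33.5; 5.00: 31.3, 26.5

(standard deviation of a reading: 0.5 percentage points)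

- which of the two there is more of at the end, elm (target / over-reaction product)
- which of the two there is more of at the end, cedar (target / over-reaction product)
- which of the two there is more of at the end, oak (target / over-reaction product)
- how much target is there at the end, in percent of the substrate charged: elm
- how much target is there at the end, in percent of the substrate charged: cedar
- how much target is there at the end, in percent of the substrate charged: oak

- a species is counted by the substrate in it: one target or over-reaction product counts as two

2. My decision was at which of the three times to stop the flask at 0.10 M of substrate if target was to stay ahead of what it turns into.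

3. In the green run, between 2.00 min and 5.00 min, R gained 21 percentage points while target averaged 28.6%. That ratio is 0.248 min⁻¹. The violet run, charged 2.24 times as strongly, read 0.233 min⁻¹ between 3.00 min and 5.00 min. The ratio did not follow the charge, so I took the mean as the drain constant d, 0.240 min⁻¹, an apparent first-order constant for target.

4. Turned into a time, this is τ = 1/d, 4.16 min: the catch-up time, in which R, starting from nothing and fed at d, reaches a target standing near one level.

5. Elm's time is shorter than τ, narrowly, and cedar's and oak's are longer. So I chose to stop at elm, expecting target just ahead.

6. The forecast gave target 32% for elm, 24.8% for cedar and 14% for oak, with target ahead in elm and over-reaction product ahead in cedar and oak. It noted: “Target and product cross near 4.2 min in both earlier runs”.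

7. The flasks gave target 33.6% in elm, 26.4% in cedar and 15.9% in oak. Over-reaction product stood at 24.5%, 36.0% and 51.8%, so stopping at elm does keep target ahead.

    target → over-reaction product (k = 0.00320 s⁻¹)
    2 substrate ⇌ target (K = 25.0 L mol⁻¹, k = 0.0500 L mol⁻¹ s⁻¹)
    target ⇌ isomer of the product (K = 0.760, k = 7.50 × 10⁻⁴ s⁻¹)

8. R was over-reaction product plus isomer of the product. In cedar, from 3.00 min to 6.00 min, d gives R a gain of 23 points, and it gained 22 points. The step from target to over-reaction product is a part of that feed: oak, run without it, ended at 50.4% target instead of 15.9%. A second flask, the same charge as cedar read at 1.5 min, held 35.9% target; from that reading to cedar at 3.00 min, d gives a gain of 13 points, and R gained 13 points.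

(All runs are calculated from invented constants.)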